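**Retrosynthetic overview**
1. The last bond made is the aryl C5–O bond. The target comes from its 7,4'-dipivalate lacking the 5-OMe group by C4=O-directed C–H methoxylation, with ester methanolysis in the same flask.
2. The dipivalate comes from 7,4'-dihydroxy-3',5'-dimethoxy-6-methylisoflavone by masking the two phenols.
3. The isoflavone comes from a 2,4-dihydroxy-5-methyl deoxybenzoin plus one carbon from DMF. Ring C closes through the O1–C2 bond.
4. The deoxybenzoin comes from 4-methylresorcinol (ring A, which fixes 6-Me and 7-OH) and homosyringic acid (ring B).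
5. Rings A and B are bought. Ring C is the only ring built (step 1). The C5–O bond is formed last (step 3).

Assumption: the SMILES holds no stereocentre, stereogenic axis or E/Z element, so the target is achiral and no stereocontrol is needed.

**Step 1**
Reactants: 1 4-methylresorcinol; 2 2-(4-hydroxy-3,5-dimethoxyphenyl)acetic acid (homosyringic acid)
Product: 4 7-hydroxy-3-(4-hydroxy-3,5-dimethoxyphenyl)-6-methyl-4H-chromen-4-one, via deoxybenzoin 3 (not isolated)
Conditions: BF3·OEt2 (solvent), 85 °C, 2 h, Ar; cool, DMF, then MsCl (3 equiv) in DMF, 50 → 75 °C, 2 h; pour into cold aq NaOAc, filter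
Reagents that add atoms: N,N-dimethylformamide, CN(C)C=O (supplies C2–H)
Why: BF3-promoted Friedel–Crafts acylation attacks the only open position of 1 that is ortho/para to both hydroxyls, then the Vilsmeier-type reagent from DMF/MsCl formylates the activated CH2 and the single ortho-OH closes ring C by O1–C2 bond formation with loss of Me2NH (one-pot deoxybenzoin isoflavone synthesis, tolerant of free phenols), so the 6-methyl regiochemistry is unambiguous and no stereocentre is formed.

**Step 2**
Reactants: 4 7-hydroxy-3-(4-hydroxy-3,5-dimethoxyphenyl)-6-methyl-4H-chromen-4-one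
Product: 5 3-[3,5-dimethoxy-4-(pivaloyloxy)phenyl]-6-methyl-4-oxo-4H-chromen-7-yl pivalate
Conditions: PivCl (2.6 equiv), Et3N (3.5 equiv), DMAP (10 mol %), CH2Cl2, 0 °C → rt, 12 h
Reagents that add atoms: pivaloyl chloride, CC(C)(C)C(=O)Cl
Why: DMAP-catalysed O-acylation masks both phenols as bulky, electron-withdrawing esters that resist acidic methanol and lower the oxidation sensitivity of rings A and B, while nothing else in 4 is acylable.

**Step 3**
Reactants: 5 3-[3,5-dimethoxy-4-(pivaloyloxy)phenyl]-6-methyl-4-oxo-4H-chromen-7-yl pivalate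
Product: 7 7-hydroxy-3-(4-hydroxy-3,5-dimethoxyphenyl)-5-methoxy-6-methyl-4H-chromen-4-one (target), via 5-methoxy dipivalate 6 (not isolated)
Conditions: Pd(OAc)2 (10 mol %), MsOH (0.5 equiv), K2S2O8 (2.5 equiv), MeOH/1,2-dichloroethane 1:1, 55 °C, 24 h; filter through Celite (removes undissolved oxidant and salts); then K2CO3 (5 equiv), MeOH, Ar, rt → 40 °C, 6 h; acidic work-up
Reagents that add atoms: methanol, CO
Why: Proposed new method: carbonyl-directed C5–H methoxylation of a chromone, in which the pyrone C4=O (about as Lewis basic as an amide oxygen) binds the cationic divalent palladium formed from Pd(OAc)2/MsOH, concerted metalation–deprotonation takes the peri C5–H (the only C–H that gives a five-membered palladacycle), persulfate oxidises this to a tetravalent palladium methanol/methoxide complex, and C–O reductive elimination gives 6, whose pivalates are then removed by base methanolysis once the oxidant is filtered off; the closest known reaction types are the Pd(OAc)2/K2S2O8 ortho-C–H alkoxylation of anilides, N-methoxybenzamides and benzonitriles in alcohols and the [RuCl2(p-cymene)]2-catalysed C5–H hydroxylation of chromones and flavones, and no stereocentre is formed.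

**Compound list**
1 | 4-methylbenzene-1,3-diol (4-methylresorcinol) | Cc1ccc(O)cc1O | starting material
2 | 2-(4-hydroxy-3,5-dimethoxyphenyl)acetic acid | COc1cc(CC(=O)O)cc(OC)c1O | starting material
3 | 1-(2,4-dihydroxy-5-methylphenyl)-2-(4-hydroxy-3,5-dimethoxyphenyl)ethan-1-one | COc1cc(CC(=O)c2cc(C)c(O)cc2O)cc(OC)c1O | intermediate
4 | 7-hydroxy-3-(4-hydroxy-3,5-dimethoxyphenyl)-6-methyl-4H-chromen-4-one | COc1cc(-c2coc3cc(O)c(C)cc3c2=O)cc(OC)c1O | intermediate
5 | 3-[3,5-dimethoxy-4-(pivaloyloxy)phenyl]-6-methyl-4-oxo-4H-chromen-7-yl pivalate | COc1cc(-c2coc3cc(OC(=O)C(C)(C)C)c(C)cc3c2=O)cc(OC)c1OC(=O)C(C)(C)C | intermediate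
6 | 3-[3,5-dimethoxy-4-(pivaloyloxy)phenyl]-5-methoxy-6-methyl-4-oxo-4H-chromen-7-yl pivalate | COc1cc(-c2coc3cc(OC(=O)C(C)(C)C)c(C)c(OC)c3c2=O)cc(OC)c1OC(=O)C(C)(C)C | intermediate
7 | 7-hydroxy-3-(4-hydroxy-3,5-dimethoxyphenyl)-5-methoxy-6-methyl-4H-chromen-4-one | COc1cc(-c2coc3cc(O)c(C)c(OC)c3c2=O)cc(OC)c1O | target

**Total step count:** 3. **Longest linear sequence:** 3.

**Steps most likely to fail**

Step 3 (the proposed new step). The risks are:
- The carbonyl is a weak donor in a coordinating alcohol.
- C5–H is crowded by the 6-methyl group.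
- Palladation could compete at C2'/C6' through a six-membered chelate, or at C8.
- Ring B could be over-oxidised.

The fallback uses known chemistry, sets out from 5 and comes back at 6. Compound 5 is heated with [RuCl2(p-cymene)]2 (5 mol %) and PhI(OCOCF3)2 (2 equiv) in TFA/TFAA at 80 °C, the established carbonyl-directed C5–H oxygenation of chromones. This gives 3-[3,5-dimethoxy-4-(pivaloyloxy)phenyl]-6-methyl-4-oxo-5-(trifluoroacetoxy)-4H-chromen-7-yl pivalate F3. Aqueous work-up hydrolyses it to 3-[3,5-dimethoxy-4-(pivaloyloxy)phenyl]-5-hydroxy-6-methyl-4-oxo-4H-chromen-7-yl pivalate F4. Its only free hydroxyl, the chelated 5-OH, is methylated with MeI/K2CO3 in refluxing dry acetone to give 6. Compound 6 is then carried to 7 with K2CO3/MeOH as in the route.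

Step 1. The risks are a low yield in the hot BF3·OEt2 acylation with the electron-rich acid 2 and tar formation in the one-pot formylation. The fallback sets out from 1 and comes back at 4. It replaces the acid acylation by a Houben–Hoesch reaction and changes the one-carbon donor. Compound 1 and purchased (4-hydroxy-3,5-dimethoxyphenyl)acetonitrile are treated with ZnCl2 and HCl gas in Et2O at 0 °C. This precipitates 1-(2,4-dihydroxy-5-methylphenyl)-2-(4-hydroxy-3,5-dimethoxyphenyl)ethan-1-iminium chloride F1. Boiling water hydrolyses it to 3, now isolated and recrystallised. Ring C is closed with HC(OEt)3 in pyridine with catalytic piperidine at 120 °C to give 4.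

Step 2. The risks are the poor solubility of 4 and sluggish acylation of the doubly flanked 4'-OH. The fallback reverses the order to protect first and cyclise second. It sets out from 3, obtained by stopping step 1 after the acylation stage with an aqueous work-up, and comes back at 5. The soluble ketone 3 is treated with PivCl (2.1 equiv), Et3N and DMAP in CH2Cl2 at 0 °C, which leaves the chelated 2-OH free. This gives 4-{2-[3,5-dimethoxy-4-(pivaloyloxy)phenyl]acetyl}-5-hydroxy-2-methylphenyl pivalate F2. It is cyclised under acidic conditions (BF3·OEt2, DMF, MsCl, 60 °C), which the esters survive, directly to 5.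

**Further compounds**
F1 | step 1 | 1-(2,4-dihydroxy-5-methylphenyl)-2-(4-hydroxy-3,5-dimethoxyphenyl)ethan-1-iminium chloride | COc1cc(CC(=[NH2+])c2cc(C)c(O)cc2O)cc(OC)c1O.[Cl-]
F2 | step 2 | 4-{2-[3,5-dimethoxy-4-(pivaloyloxy)phenyl]acetyl}-5-hydroxy-2-methylphenyl pivalate | COc1cc(CC(=O)c2cc(C)c(OC(=O)C(C)(C)C)cc2O)cc(OC)c1OC(=O)C(C)(C)C
F3 | step 3 | 3-[3,5-dimethoxy-4-(pivaloyloxy)phenyl]-6-methyl-4-oxo-5-(trifluoroacetoxy)-4H-chromen-7-yl pivalate | COc1cc(-c2coc3cc(OC(=O)C(C)(C)C)c(C)c(OC(=O)C(F)(F)F)c3c2=O)cc(OC)c1OC(=O)C(C)(C)C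
F4 | step 3 | 3-[3,5-dimethoxy-4-(pivaloyloxy)phenyl]-5-hydroxy-6-methyl-4-oxo-4H-chromen-7-yl pivalate | COc1cc(-c2coc3cc(OC(=O)C(C)(C)C)c(C)c(O)c3c2=O)cc(OC)c1OC(=O)C(C)(C)C
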